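**Retrosynthetic overview**
1. Target 19 ← selective saponification of the side-chain methyl ester of tropone diester 18.
2. 18 ← one-pot Rh-catalysed furan annulation, formal [4+3] cycloaddition and aromatization joining α-diazo spirolactone 11, propyne 15 and siloxyvinyl diazoester 14. The furan ring and the seven-membered ring both form in this operation.
3. 11 ← spirolactone 9 ← exocyclic alkene 8 by radical carbolactonization, which sets the spiro carbon.
4. 8 ← (S)-(+)-carvone 3 by two α′-substitutions (methyl, then the C3 chain anti to isopropenyl), double conjugate reduction, hydration and methylenation.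
5. Ring order: cyclohexane (from carvone) → spirolactone (the later dihydrofuran) → furan plus seven-membered ring → tropone.

Assumption: the cyclohexane carbons are labelled as in a drimane (C9 spiro, C8 CHMe, C10 quaternary, C5 CH–CMe2OH); the target SMILES then reads 5S,8S,9S,10R, the mirror image of the usual phenylspirodrimane series, which maps onto (S)-(+)-carvone.

**Route**

Step 1
Reactants: 1 methyl propiolate
Product: 2 methyl (Z)-3-iodoacrylate
Conditions: NaI, AcOH, 70 °C
Reagents that add atoms: sodium iodide [Na+].[I-]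
Why: Conjugate hydroiodination of the ynoate (iodide adds at C3, anti protonation) gives the Z-iodoacrylate; no stereocenter.

Step 2
Reactants: 3 (S)-(+)-carvone
Product: 4 (5S,6R)-6-methylcarvone (methyl trans to isopropenyl)
Conditions: LiN(i-Pr)2, THF, −78 °C; MeI, −78 → 0 °C
Reagents that add atoms: iodomethane CI
Why: Kinetic α′-enolate alkylation of the enone anti to the isopropenyl group; this centre is re-enolized in step 3, so its configuration is inconsequential.

Step 3
Reactants: 4 (5S,6R)-6-methylcarvone, 2 methyl (Z)-3-iodoacrylate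
Product: 5 methyl (Z)-3-[1,3-dimethyl-2-oxo-6-(prop-1-en-2-yl)cyclohex-3-en-1-yl]prop-2-enoate (propenoate trans, methyl cis to isopropenyl)
Conditions: LiN(i-Pr)2, THF, −78 °C; then 2, −78 → −20 °C
Reagents that add atoms: none
Why: Addition–elimination (vinylic substitution) of the α′-enolate on the β-iodoacrylate; attack anti to isopropenyl sets the quaternary carbon, and fast loss of iodide from the β-iodo ester enolate prevents the second intramolecular Michael addition (bicyclo[2.2.2]octanone) that acrylates give.

Step 4
Reactants: 5 dienone enoate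
Product: 6 methyl 3-[1,3-dimethyl-2-oxo-6-(prop-1-en-2-yl)cyclohexyl]propanoate (C3 methyl equatorial, trans to the C1 methyl)
Conditions: [(Ph3P)CuH]6 (5 mol %), PhMe2SiH, t-BuOH, toluene, rt; then NaOMe (cat.), MeOH, rt
Reagents that add atoms: none
Why: Copper hydride conjugate reduction (Stryker type) of enone and enoate leaves the isolated alkene; methoxide equilibration puts the only epimerizable centre (C8 methyl) equatorial, trans to the axial quaternary methyl.

Step 5
Reactants: 6 keto ester with isopropenyl group
Product: 7 methyl 3-[6-(2-hydroxypropan-2-yl)-1,3-dimethyl-2-oxocyclohexyl]propanoate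
Conditions: Co(acac)2 (10 mol %), PhSiH3, O2 (1 atm), i-PrOH/THF, rt
Reagents that add atoms: dioxygen O=O
Why: Mukaiyama hydration (cobalt hydride hydrogen-atom transfer, O2 trapping) gives the Markovnikov tertiary alcohol; ketone and ester are inert; no new stereocenter.

Step 6
Reactants: 7 hydroxy keto ester
Product: 8 methyl 3-[6-(2-hydroxypropan-2-yl)-1,3-dimethyl-2-methylidenecyclohexyl]propanoate
Conditions: Zn, CH2Br2, TiCl4 (preformed reagent), THF/CH2Cl2, 0 °C → rt
Reagents that add atoms: dibromomethane BrCBr
Why: Takai–Lombardo methylenation works on hindered, enolizable ketones without epimerization and does not touch the ester.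

Step 7
Reactants: 8 exocyclic alkene
Product: 9 methyl 3-[7-(2-hydroxypropan-2-yl)-6,10-dimethyl-2-oxo-1-oxaspiro[4.5]decan-6-yl]propanoate (lactone O axial, anti to the C6 methyl)
Conditions: BrCH2CO2H, fac-Ir(ppy)3 (1 mol %), 2,6-lutidine, MeCN, blue LEDs, rt
Reagents that add atoms: bromoacetic acid OC(=O)CBr
Why: Photoredox radical–polar crossover carbolactonization: the carboxymethyl radical adds to the CH2 terminus, the tertiary radical is oxidized to the cation and the carboxylate closes axially, anti to the axial quaternary methyl, setting the spiro carbon (O axial, CH2 equatorial) as in the target.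

Step 8
Reactants: 9 spirolactone
Product: 11 α-diazo spirolactone, via trifluoroacetyl lactone 10 (not isolated)
Conditions: LiN(SiMe3)2 (2.2 equiv), THF, −78 °C; CF3CO2CH2CF3; then MeSO2N3, Et3N, MeCN, rt
Reagents that add atoms: 2,2,2-trifluoroethyl trifluoroacetate FC(F)(F)COC(=O)C(F)(F)F (acyl group of 10 only); methanesulfonyl azide CS(=O)(=O)N=[N+]=[N-]
Why: Danheiser detrifluoroacetylative diazo transfer; the lactone α-CH2 is clearly more acidic than the open-chain ester α-CH2, so only the lactone is activated; stereocenters untouched.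

Step 9
Reactants: 12 methyl 3-oxopentanoate
Product: 13 methyl 2-diazo-3-oxopentanoate
Conditions: 4-AcNHC6H4SO2N3, Et3N, MeCN, 0 °C → rt
Reagents that add atoms: 4-acetamidobenzenesulfonyl azide CC(=O)Nc1ccc(cc1)S(=O)(=O)N=[N+]=[N-]
Why: Regitz diazo transfer to the active methylene.

Step 10
Reactants: 13 methyl 2-diazo-3-oxopentanoate
Product: 14 methyl (Z)-3-(tert-butyldimethylsilyloxy)-2-diazopent-3-enoate
Conditions: t-BuMe2SiOTf, Et3N, CH2Cl2, 0 °C
Reagents that add atoms: tert-butyldimethylsilyl trifluoromethanesulfonate CC(C)(C)[Si](C)(C)OS(=O)(=O)C(F)(F)F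
Why: O-silylation of the ketone enol gives the siloxyvinyl diazoacetate used as the vinylcarbenoid precursor in Davies-type [4+3] chemistry.

Step 11
Reactants: 11 α-diazo spirolactone, 15 propyne, 14 siloxyvinyl diazoester
Product: 18 tropone diester (methyl ester of the target), via spiro alkoxyfuran 16 (not isolated), via oxabicyclic silyl enol ether 17 (not isolated)
Conditions: Rh2(OAc)4 (2 mol %), propyne (excess), CH2Cl2, 0 °C → rt; purge; then 14 (slow addition), rt → 40 °C; then n-Bu4NF, AcOH, THF, rt
Reagents that add atoms: none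
Why: Proposed new method: the Rh carbenoid from 11 adds to propyne and the lactone carbonyl oxygen closes on the new vinyl carbenoid (closest known type: formal [3+2] furan annulation of α-diazocarbonyls with alkynes) to give 2-alkoxyfuran 16; its only unhindered double bond is cyclopropanated at the methyl-bearing α-carbon by the carbenoid from 14 and Cope rearrangement of the cis-divinylcyclopropane (Davies tandem cyclopropanation/Cope, a formal [4+3] cycloaddition) gives oxabicycle 17; fluoride then triggers β-alkoxide elimination from the β-keto ester and loss of water to the tropone, and a zwitterionic ring-opening of the alkoxyfuran would lead to a dienyl lactone that converges on the same tropone; no stereocenter is created.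

Step 12
Reactants: 18 tropone diester
Product: 19 target acid CNP0448476.1
Conditions: LiOH (1.5 equiv), THF/H2O, 0 °C; then 1 M HCl to pH 3
Reagents that add atoms: lithium hydroxide [Li+].[OH-]
Why: Saponification of the unhindered aliphatic methyl ester; the tropone ester flanked by C=O and C–Me is far slower; stereocenters untouched.

**Compound list**

1 | methyl propiolate | C#CC(=O)OC | starting material
2 | methyl (Z)-3-iodoacrylate | I/C=C\C(=O)OC | intermediate
3 | (S)-(+)-carvone | CC1=CC[C@@H](CC1=O)C(C)=C | starting material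
4 | (5S,6R)-2,6-dimethyl-5-(prop-1-en-2-yl)cyclohex-2-en-1-one | O=C1C(C)=CC[C@H](C(C)=C)[C@H]1C | intermediate
5 | methyl (Z)-3-[1,3-dimethyl-2-oxo-6-(prop-1-en-2-yl)cyclohex-3-en-1-yl]prop-2-enoate, propenoate trans to isopropenyl | O=C1C(C)=CC[C@H](C(C)=C)[C@@]1(C)/C=C\C(=O)OC | intermediate
6 | methyl 3-[1,3-dimethyl-2-oxo-6-(prop-1-en-2-yl)cyclohexyl]propanoate, C3 methyl trans to C1 methyl | O=C1[C@@H](C)CC[C@H](C(C)=C)[C@@]1(C)CCC(=O)OC | intermediate
7 | methyl 3-[6-(2-hydroxypropan-2-yl)-1,3-dimethyl-2-oxocyclohexyl]propanoate | O=C1[C@@H](C)CC[C@H](C(C)(C)O)[C@@]1(C)CCC(=O)OC | intermediate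
8 | methyl 3-[6-(2-hydroxypropan-2-yl)-1,3-dimethyl-2-methylidenecyclohexyl]propanoate | C=C1[C@@H](C)CC[C@H](C(C)(C)O)[C@@]1(C)CCC(=O)OC | intermediate
9 | methyl 3-[7-(2-hydroxypropan-2-yl)-6,10-dimethyl-2-oxo-1-oxaspiro[4.5]decan-6-yl]propanoate, lactone O anti to C6 methyl | O=C1CC[C@]2(O1)[C@@H](C)CC[C@H](C(C)(C)O)[C@@]2(C)CCC(=O)OC | intermediate
10 | 3-(trifluoroacetyl) derivative of spirolactone 9 | O=C1C(C(=O)C(F)(F)F)C[C@]2(O1)[C@@H](C)CC[C@H](C(C)(C)O)[C@@]2(C)CCC(=O)OC | intermediate
11 | 3-diazo derivative of spirolactone 9 | O=C1C(=[N+]=[N-])C[C@]2(O1)[C@@H](C)CC[C@H](C(C)(C)O)[C@@]2(C)CCC(=O)OC | intermediate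
12 | methyl 3-oxopentanoate | CCC(=O)CC(=O)OC | starting material
13 | methyl 2-diazo-3-oxopentanoate | CCC(=O)C(=[N+]=[N-])C(=O)OC | intermediate
14 | methyl (Z)-3-(tert-butyldimethylsilyloxy)-2-diazopent-3-enoate | C/C=C(\O[Si](C)(C)C(C)(C)C)C(=[N+]=[N-])C(=O)OC | intermediate
15 | propyne | CC#C | starting material
16 | spiro 5'-methyl-2',3'-dihydrofuro[2,3-b]furan (2-alkoxyfuran) with the cyclohexane of 9 | Cc1cc2c(o1)O[C@@]3(C2)[C@@H](C)CC[C@H](C(C)(C)O)[C@@]3(C)CCC(=O)OC | intermediate
17 | 8-oxabicyclo[3.2.1]octa-2,6-diene silyl enol ether fused to the spiro dihydrofuran (mixture at the new ring carbons) | COC(=O)C1=C(O[Si](C)(C)C(C)(C)C)C(C)C23OC1(C)C=C2C[C@]4(O3)[C@@H](C)CC[C@H](C(C)(C)O)[C@@]4(C)CCC(=O)OC | intermediate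
18 | tropone diester, methyl ester of the target | COC(=O)c1c(C)cc2c(c(C)c1=O)O[C@@]1(C2)[C@@H](C)CC[C@H](C(C)(C)O)[C@@]1(C)CCC(=O)OC | intermediate
19 | CNP0448476.1 | COC(=O)c1c(C)cc2c(c(C)c1=O)O[C@@]1(C2)[C@@H](C)CC[C@H](C(C)(C)O)[C@@]1(C)CCC(=O)O | target

**Step count and risks**

Total steps: 12. Longest linear sequence: 9 (steps 2–8, 11, 12 from (S)-carvone).

Most likely to fail:

Step 11. The lactone carbenoid has β-hydrogens (1,2-hydride shift to a butenolide), may stop at the cyclopropene, may insert into the free tertiary O–H, and the alkoxyfuran may ring-open instead of cyclizing. Fallback: set out from 11. Condense 12 with chloroacetone (pyridine, Feist–Benary) to the furan ester methyl 2-ethyl-4-methylfuran-3-carboxylate F1. Treat 11 with F1 and Rh2(OAc)4: the carbenoid attacks the only free α-position of the furan and the furan unravels (carbenoid furan ring-opening) to the keto dienyl spirolactone F2, whose ring-derived double bond is E. KOt-Bu then closes the seven-membered ring by intramolecular Claisen condensation of the ethyl-ketone enolate on the lactone carbonyl, and acidification re-forms the vinylogous ester with loss of water. This replaces the cycloaddition by ring-opening and condensation and comes back to the route at 18.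

Step 3. The hindered enolate may act as a base or add reversibly, and the dienone product can re-add enolate. Fallback: set out from 4. Make the trimethylsilyl dienol ether F3 (LiN(i-Pr)2, Me3SiCl), alkylate it in a Mukaiyama-type reaction with methyl 3,3-dimethoxypropanoate and TiCl4 to the β-methoxy ester F4, and eliminate methanol with DBU to the (E)-enoate F5. F5 is reduced under the step 4 conditions, so the fallback comes back to the route at 6.

Step 7. The hindered tertiary radical may be oxidized slowly, or the cation may eliminate instead of lactonizing. Fallback: set out from 8. Epoxidize with mCPBA (oxygen delivered anti to the axial quaternary methyl) to the spiro-epoxide F6, open it at CH2 with sodium dimethyl malonate in MeOH so that the tertiary alkoxide lactonizes to the α-carbomethoxy spirolactone F7, and decarboxylate (LiCl, wet DMSO, 130 °C, Krapcho). This polar sequence comes back to the route at 9.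

Further compounds
F1 | step 11 | methyl 2-ethyl-4-methylfuran-3-carboxylate | CCc1occ(C)c1C(=O)OC
F2 | step 11 | keto dienyl spirolactone from furan ring-opening (ring-derived double bond E, exocyclic double bond E/Z) | CCC(=O)/C(C(=O)OC)=C(C)\C=C1C[C@]2(OC1=O)[C@@H](C)CC[C@H](C(C)(C)O)[C@@]2(C)CCC(=O)OC
F3 | step 3 | trimethylsilyl dienol ether of 4 | C[Si](C)(C)OC1=C(C)[C@@H](C(C)=C)CC=C1C
F4 | step 3 | methyl 3-methoxy-3-[1,3-dimethyl-2-oxo-6-(prop-1-en-2-yl)cyclohex-3-en-1-yl]propanoate (mixture at the methoxy carbon) | O=C1C(C)=CC[C@H](C(C)=C)[C@@]1(C)C(OC)CC(=O)OC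
F5 | step 3 | (E)-isomer of 5 | O=C1C(C)=CC[C@H](C(C)=C)[C@@]1(C)/C=C/C(=O)OC
F6 | step 7 | spiro-epoxide of 8 (oxygen anti to the quaternary methyl) | C1O[C@]12[C@@H](C)CC[C@H](C(C)(C)O)[C@@]2(C)CCC(=O)OC
F7 | step 7 | 3-(methoxycarbonyl) derivative of spirolactone 9 (mixture at C3) | COC(=O)C1C[C@]2(OC1=O)[C@@H](C)CC[C@H](C(C)(C)O)[C@@]2(C)CCC(=O)OC
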